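1. Numbering is that of the benzofuran core (O1, C2, C3, C3a, C4 to C7, C7a): ring A is the benzo ring, ring B the dihydrofuran ring, ring C the 4-hydroxy-3,5-dimethoxyphenyl ring. Rings A and C are bought, and ring B is the only ring made (step 6).
2. Target ⇐ one global hydride reduction of a 2,3-trans 3-formyl benzofuranyl acrylate pivalate (CHO → CH2OH, CO2Me → allylic alcohol, OPiv → OH). The 3-formyl group ⇐ a 3-vinyl group by oxidative cleavage, with C3 equilibrated from cis to trans at the aldehyde.
3. Ring B ⇐ one-flask catalytic asymmetric allylboration / fluoride-relayed SNAr. C2–C3 comes from adding an (E)-γ-aryl allylboronate (ring A) to the ring C aldehyde, and O1–C7a from attack of the new C2 oxygen on a C7a–F bond.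
4. Enabling feature: in ring A the oxygen-bearing C7a is para to C5, the carbon that carries the three-carbon chain. Held at the acrylate oxidation level, this chain stabilises the Meisenheimer intermediate of substitution at C7a, and C2(O)–C3(aryl) is the retron of an aldehyde α-arylallylation once the C3 hydroxymethyl is written as vinyl.
5. Ring A boronate ⇐ 1-bromo-2-fluoro-3-methoxybenzene by C–H borylation at the future C5, oxidative Heck reaction, vinylation and cross-metathesis; ring C aldehyde ⇐ syringaldehyde pivalate.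

Key step: step 6

Remark on the chemistry: the SMILES is read as the 2,3-trans (2R,3S) isomer. C2 is fixed in step 6 and not touched again, whereas C3 leaves step 6 cis and is set trans by thermodynamic epimerisation in step 7. Compounds 1, 3, 5, 7, 9, B2pin2 and pivaloyl chloride are taken as catalogue compounds.

Step 1
Reactants: 1 1-bromo-2-fluoro-3-methoxybenzene
Product: 2 2-(3-bromo-4-fluoro-5-methoxyphenyl)-4,4,5,5-tetramethyl-1,3,2-dioxaborolane
Conditions: [Ir(OMe)(cod)]2 (1.5 mol%), 4,4'-di-tert-butyl-2,2'-bipyridine (3 mol%), B2pin2 (1.0 equiv), THF, 80 °C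
Reagents that add atoms: bis(pinacolato)diboron, CC1(C)OB(OC1(C)C)B1OC(C)(C)C(C)(C)O1
Why: Iridium-catalysed aromatic C–H borylation is sterically governed and should go to the only C–H of 1 that has no ortho substituent (para to fluorine, the future C5), leaving the C–Br bond intact.

Step 2
Reactants: 2 2-(3-bromo-4-fluoro-5-methoxyphenyl)-4,4,5,5-tetramethyl-1,3,2-dioxaborolane; 3 methyl acrylate
Product: 4 methyl (E)-3-(3-bromo-4-fluoro-5-methoxyphenyl)prop-2-enoate
Conditions: Pd(OAc)2 (5 mol%), 2,9-dimethyl-1,10-phenanthroline (6 mol%), O2 (1 atm), DMF, 50 °C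
Reagents that add atoms: none
Why: Oxidative (boron) Heck reaction: transmetalation of the aryl–boron bond to divalent palladium, syn insertion of the acrylate and β-hydride elimination should give the E-cinnamate, and since the cycle needs no phosphine-ligated zerovalent palladium the C–Br bond should survive.

Step 3
Reactants: 4 methyl (E)-3-(3-bromo-4-fluoro-5-methoxyphenyl)prop-2-enoate; 5 2-ethenyl-4,4,5,5-tetramethyl-1,3,2-dioxaborolane
Product: 6 methyl (E)-3-(3-ethenyl-4-fluoro-5-methoxyphenyl)prop-2-enoate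
Conditions: PdCl2(dppf) (3 mol%), K2CO3 (2 equiv), 1,4-dioxane/H2O 9:1, 80 °C
Reagents that add atoms: none
Why: Suzuki–Miyaura cross-coupling at the only C–Br bond should install the vinyl group, the C–F bond being inert to zerovalent palladium under these conditions.

Step 4
Reactants: 6 methyl (E)-3-(3-ethenyl-4-fluoro-5-methoxyphenyl)prop-2-enoate; 7 4,4,5,5-tetramethyl-2-(prop-2-en-1-yl)-1,3,2-dioxaborolane
Product: 8 methyl (E)-3-{4-fluoro-3-methoxy-5-[(E)-3-(4,4,5,5-tetramethyl-1,3,2-dioxaborolan-2-yl)prop-1-en-1-yl]phenyl}prop-2-enoate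
Conditions: second-generation Grubbs catalyst (5 mol%), 7 (3 equiv), CH2Cl2, 40 °C
Reagents that add atoms: none
Why: Olefin cross-metathesis of a styrene with excess allylboronic ester should give the E-configured γ-aryl allylboronate with ethene as the only by-product, while the 1,2-disubstituted, ester-conjugated acrylate double bond should stay a spectator.

Step 5
Reactants: 9 syringaldehyde (4-hydroxy-3,5-dimethoxybenzaldehyde)
Product: 10 4-formyl-2,6-dimethoxyphenyl 2,2-dimethylpropanoate
Conditions: pivaloyl chloride (1.2 equiv), Et3N, DMAP (cat.), CH2Cl2, 0 °C → rt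
Reagents that add atoms: pivaloyl chloride, CC(C)(C)C(Cl)=O
Why: DMAP-catalysed O-acylation gives a pivalate that is shielded by the two flanking methoxy groups, so it should survive fluoride, osmium and amine base yet be cleaved by the hydride in step 8.

Step 6
Reactants: 8 methyl (E)-3-{4-fluoro-3-methoxy-5-[(E)-3-(4,4,5,5-tetramethyl-1,3,2-dioxaborolan-2-yl)prop-1-en-1-yl]phenyl}prop-2-enoate; 10 4-formyl-2,6-dimethoxyphenyl 2,2-dimethylpropanoate
Product: 12 methyl (E)-3-[(2R,3S)-2-{4-[(2,2-dimethylpropanoyl)oxy]-3,5-dimethoxyphenyl}-3-ethenyl-7-methoxy-2,3-dihydro-1-benzofuran-5-yl]prop-2-enoate (2,3-cis), via homoallylic pinacol borate 11 (not isolated)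
Conditions: (R)-TRIP [(R)-3,3'-bis(2,4,6-triisopropylphenyl)-1,1'-binaphthyl-2,2'-diyl hydrogen phosphate] (5 mol%), 4 Å molecular sieves, toluene, −30 → 0 °C; then CsF (3 equiv), DMSO, 60 °C, same flask
Reagents that add atoms: none
Why: Mechanism: the chiral phosphoric acid binds the boronate of 8 (P–OH to the pseudo-axial boronate oxygen) and the formyl C–H of 10 (to P=O), so that the (E)-allyl unit adds through a closed six-membered chair to the Re face of the aldehyde, making C2–C3 and giving borate 11; fluoride then cleaves the B–O bond of 11 (B–F bond formation), the freed C2 alkoxide attacks C7a, and the fluoride it expels carries the chain on. The closest known reaction types are the chiral phosphoric acid-catalysed allyl- and (E)-crotylboration of aryl aldehydes with pinacol boronates and the intramolecular SNAr etherification of 2-(2-fluoroaryl)ethanols to 2,3-dihydrobenzofurans. Ring B closes by 5-exo-trig addition of O1 to C7a, whose Meisenheimer intermediate is stabilised through the para carbon C5 by the acrylate, followed by loss of fluoride. C2 (R) is controlled by the catalyst through the aldehyde face, and C3 (S, cis to the C2 aryl group) by the E geometry of 8 relayed through the chair (anti adduct); because C3 is equilibrated in step 7, only the facial selectivity is critical, and any Z-boronate or syn adduct should converge on the same compound 14. The step needs chemoselectivity for the aldehyde over the two esters, which the mild allylboronate secures, and O-arylation without base damage, which is secured because C–C bond formation is irreversible (no retro-reaction at the alkoxide stage) and because neutral fluoride should leave the benzylic and allylic C3–H, the pivalate and the acrylate alone.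

Step 7
Reactants: 12 methyl (E)-3-[(2R,3S)-2-{4-[(2,2-dimethylpropanoyl)oxy]-3,5-dimethoxyphenyl}-3-ethenyl-7-methoxy-2,3-dihydro-1-benzofuran-5-yl]prop-2-enoate
Product: 14 methyl (E)-3-[(2R,3R)-2-{4-[(2,2-dimethylpropanoyl)oxy]-3,5-dimethoxyphenyl}-3-formyl-7-methoxy-2,3-dihydro-1-benzofuran-5-yl]prop-2-enoate (2,3-trans), via cis-aldehyde 13 (not isolated)
Conditions: OsO4 (2 mol%), NaIO4 (3 equiv), 2,6-lutidine (2 equiv), 1,4-dioxane/H2O 3:1, rt; then aq Na2S2O3, Et3N (3 equiv), rt, same flask, argon
Reagents that add atoms: osmium tetroxide, O=[Os](=O)(=O)=O (catalytic oxygen carrier); sodium periodate, [Na+].[O-]I(=O)(=O)=O (terminal oxygen source)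
Why: Lemieux–Johnson oxidative cleavage should attack the electron-richer monosubstituted vinyl group in preference to the ester-conjugated acrylate double bond, and the amine then epimerises the α-aryl aldehyde at C3 through its enolate to the thermodynamically favoured 2,3-trans isomer while the non-enolisable C2 keeps its configuration.

Step 8
Reactants: 14 methyl (E)-3-[(2R,3R)-2-{4-[(2,2-dimethylpropanoyl)oxy]-3,5-dimethoxyphenyl}-3-formyl-7-methoxy-2,3-dihydro-1-benzofuran-5-yl]prop-2-enoate
Product: 15 (E)-3-[(2R,3S)-2-(4-hydroxy-3,5-dimethoxyphenyl)-3-(hydroxymethyl)-7-methoxy-2,3-dihydro-1-benzofuran-5-yl]prop-2-en-1-ol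
Conditions: i-Bu2AlH (8 equiv), CH2Cl2/THF, −78 → 0 °C; aq potassium sodium tartrate
Reagents that add atoms: none
Why: Hydride reduction with i-Bu2AlH should take the aldehyde and, by 1,2-reduction, the α,β-unsaturated ester to the primary alcohols and cleave the aryl pivalate in the same operation, with no epimerisable centre left once C3 carries CH2OH.

Compound list
1 | 1-bromo-2-fluoro-3-methoxybenzene | COc1cccc(Br)c1F | starting material
2 | 2-(3-bromo-4-fluoro-5-methoxyphenyl)-4,4,5,5-tetramethyl-1,3,2-dioxaborolane | COc1cc(B2OC(C)(C)C(C)(C)O2)cc(Br)c1F | intermediate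
3 | methyl acrylate (methyl prop-2-enoate) | C=CC(=O)OC | starting material
4 | methyl (E)-3-(3-bromo-4-fluoro-5-methoxyphenyl)prop-2-enoate | COC(=O)/C=C/c1cc(OC)c(F)c(Br)c1 | intermediate
5 | 2-ethenyl-4,4,5,5-tetramethyl-1,3,2-dioxaborolane (vinylboronic acid pinacol ester) | C=CB1OC(C)(C)C(C)(C)O1 | starting material
6 | methyl (E)-3-(3-ethenyl-4-fluoro-5-methoxyphenyl)prop-2-enoate | COC(=O)/C=C/c1cc(OC)c(F)c(C=C)c1 | intermediate
7 | 4,4,5,5-tetramethyl-2-(prop-2-en-1-yl)-1,3,2-dioxaborolane (allylboronic acid pinacol ester) | C=CCB1OC(C)(C)C(C)(C)O1 | starting material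
8 | methyl (E)-3-{4-fluoro-3-methoxy-5-[(E)-3-(4,4,5,5-tetramethyl-1,3,2-dioxaborolan-2-yl)prop-1-en-1-yl]phenyl}prop-2-enoate | COC(=O)/C=C/c1cc(OC)c(F)c(/C=C/CB2OC(C)(C)C(C)(C)O2)c1 | intermediate
9 | syringaldehyde (4-hydroxy-3,5-dimethoxybenzaldehyde) | COc1cc(C=O)cc(OC)c1O | starting material
10 | 4-formyl-2,6-dimethoxyphenyl 2,2-dimethylpropanoate | COc1cc(C=O)cc(OC)c1OC(=O)C(C)(C)C | intermediate
11 | 4-[(1R,2S)-2-{2-fluoro-3-methoxy-5-[(E)-3-methoxy-3-oxoprop-1-en-1-yl]phenyl}-1-[(4,4,5,5-tetramethyl-1,3,2-dioxaborolan-2-yl)oxy]but-3-en-1-yl]-2,6-dimethoxyphenyl 2,2-dimethylpropanoate | C=C[C@@H](c1cc(/C=C/C(=O)OC)cc(OC)c1F)[C@@H](OB1OC(C)(C)C(C)(C)O1)c1cc(OC)c(OC(=O)C(C)(C)C)c(OC)c1 | intermediate (not isolated)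
12 | methyl (E)-3-[(2R,3S)-2-{4-[(2,2-dimethylpropanoyl)oxy]-3,5-dimethoxyphenyl}-3-ethenyl-7-methoxy-2,3-dihydro-1-benzofuran-5-yl]prop-2-enoate (2,3-cis) | COC(=O)/C=C/c1cc(OC)c2O[C@@H](c3cc(OC)c(OC(=O)C(C)(C)C)c(OC)c3)[C@@H](C=C)c2c1 | intermediate
13 | methyl (E)-3-[(2R,3S)-2-{4-[(2,2-dimethylpropanoyl)oxy]-3,5-dimethoxyphenyl}-3-formyl-7-methoxy-2,3-dihydro-1-benzofuran-5-yl]prop-2-enoate (2,3-cis) | COC(=O)/C=C/c1cc(OC)c2O[C@@H](c3cc(OC)c(OC(=O)C(C)(C)C)c(OC)c3)[C@@H](C=O)c2c1 | intermediate (not isolated)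
14 | methyl (E)-3-[(2R,3R)-2-{4-[(2,2-dimethylpropanoyl)oxy]-3,5-dimethoxyphenyl}-3-formyl-7-methoxy-2,3-dihydro-1-benzofuran-5-yl]prop-2-enoate (2,3-trans) | COC(=O)/C=C/c1cc(OC)c2O[C@@H](c3cc(OC)c(OC(=O)C(C)(C)C)c(OC)c3)[C@H](C=O)c2c1 | intermediate
15 | (E)-3-[(2R,3S)-2-(4-hydroxy-3,5-dimethoxyphenyl)-3-(hydroxymethyl)-7-methoxy-2,3-dihydro-1-benzofuran-5-yl]prop-2-en-1-ol | COc1cc([C@@H]2Oc3c(OC)cc(/C=C/CO)cc3[C@H]2CO)cc(OC)c1O | target

Total step count: 8. Longest linear sequence: 7 (steps 1, 2, 3, 4, 6, 7, 8).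

Steps most likely to fail

Step 6. What may go wrong: erosion of aldehyde facial selectivity if the bulky γ-aryl boronate reacts partly by the uncatalysed pathway, or stalling at the borate stage so that ring closure does not follow in the same flask. Fallback (from 4 and 10, back at 12): Sonogashira coupling of 4 with propyne (PdCl2(PPh3)2, CuI, Et3N, THF, 50 °C) should give methyl (E)-3-[4-fluoro-3-methoxy-5-(prop-1-yn-1-yl)phenyl]prop-2-enoate F1, and NaBH4 reduction of 10 (MeOH, 0 °C) should give 4-(hydroxymethyl)-2,6-dimethoxyphenyl 2,2-dimethylpropanoate F2. The two are joined by the known ruthenium-catalysed transfer-hydrogenative alkyne–alcohol coupling, in which a 1-aryl-1-propyne serves as an allylmetal equivalent and gives anti-(α-aryl)homoallylic alcohols (H2Ru(CO)(PPh3)3, JOSIPHOS-type ligand SL-J009-1 in the enantiomeric form that gives the 1R carbinol, THF, 95 °C). This should give 4-[(1R,2S)-2-{2-fluoro-3-methoxy-5-[(E)-3-methoxy-3-oxoprop-1-en-1-yl]phenyl}-1-hydroxybut-3-en-1-yl]-2,6-dimethoxyphenyl 2,2-dimethylpropanoate F3, which is cyclised by base-mediated intramolecular SNAr (Cs2CO3, DMSO, 60 °C) to 12.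

Step 7. What may go wrong: over-oxidation through competing osmylation of the acrylate double bond, and incomplete cis-to-trans equilibration at C3. Fallback (from 12, back at 14): epoxidation with mCPBA (NaHCO3, CH2Cl2, rt), to which the ester-conjugated double bond is inert, should give methyl (E)-3-[(2R,3S)-2-{4-[(2,2-dimethylpropanoyl)oxy]-3,5-dimethoxyphenyl}-7-methoxy-3-(oxiran-2-yl)-2,3-dihydro-1-benzofuran-5-yl]prop-2-enoate F4 (both epimers at the oxirane carbon). Periodic acid (H5IO6, THF/H2O, 0 °C) then cleaves the epoxide to aldehyde 13, which Et3N equilibrates to 14.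

Step 4. What may go wrong: styrene self-metathesis and loss of the allylboron group on purification, leading to low conversion to the E-allylboronate. Fallback (from 4, back at 8, replacing steps 3 and 4): Suzuki–Miyaura coupling of 4 with commercial (E)-3-(4,4,5,5-tetramethyl-1,3,2-dioxaborolan-2-yl)prop-2-en-1-ol (PdCl2(dppf), K2CO3, 1,4-dioxane/H2O, 80 °C) should give methyl (E)-3-{4-fluoro-3-[(E)-3-hydroxyprop-1-en-1-yl]-5-methoxyphenyl}prop-2-enoate F5. Palladium-catalysed direct borylation of this allylic alcohol with B2pin2 ([Pd(MeCN)4](BF4)2, DMSO/MeOH, 50 °C) should then give the linear E-allylboronate 8.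

Further compounds
F1 | step 6 | methyl (E)-3-[4-fluoro-3-methoxy-5-(prop-1-yn-1-yl)phenyl]prop-2-enoate | COC(=O)/C=C/c1cc(OC)c(F)c(C#CC)c1
F2 | step 6 | 4-(hydroxymethyl)-2,6-dimethoxyphenyl 2,2-dimethylpropanoate | COc1cc(CO)cc(OC)c1OC(=O)C(C)(C)C
F3 | step 6 | 4-[(1R,2S)-2-{2-fluoro-3-methoxy-5-[(E)-3-methoxy-3-oxoprop-1-en-1-yl]phenyl}-1-hydroxybut-3-en-1-yl]-2,6-dimethoxyphenyl 2,2-dimethylpropanoate | C=C[C@@H](c1cc(/C=C/C(=O)OC)cc(OC)c1F)[C@@H](O)c1cc(OC)c(OC(=O)C(C)(C)C)c(OC)c1
F4 | step 7 | methyl (E)-3-[(2R,3S)-2-{4-[(2,2-dimethylpropanoyl)oxy]-3,5-dimethoxyphenyl}-7-methoxy-3-(oxiran-2-yl)-2,3-dihydro-1-benzofuran-5-yl]prop-2-enoate | COC(=O)/C=C/c1cc(OC)c2O[C@@H](c3cc(OC)c(OC(=O)C(C)(C)C)c(OC)c3)[C@@H](C3CO3)c2c1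
F5 | step 4 | methyl (E)-3-{4-fluoro-3-[(E)-3-hydroxyprop-1-en-1-yl]-5-methoxyphenyl}prop-2-enoate | COC(=O)/C=C/c1cc(OC)c(F)c(/C=C/CO)c1
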